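The ring bears one carbon substituent only, C7 on the quaternary carbinol carbon C1, and C1 lies para to the alkene carbon C4 of the six-membered ring. The ring is therefore traced back to the achiral para-quinol of 4-hydroxybenzyl alcohol, in which C2=C3 and C5=C6 are enantiotopic enone alkenes and C4 is a carbonyl. The key step epoxidises C2=C3 from the face of the C1 hydroxyl under NaN(SiMe3)2 and a chiral dialkyl tartrate: one oxirane ring closes and C1, C2 and C3 are fixed at once. Its precursor is the para-quinol with a free tertiary hydroxyl and O7 as a silyl ether. Osmylation of C5=C6 and a Wharton transposition that deletes the C4 oxygen complete the core.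

Key step: step 3

Convention: locants C1–C7 are those of the target in every compound (C1 quaternary carbinol carbon, C7 its CH2O carbon, C2 to C6 round the ring); with the ring drawn flat and C1→C6 running clockwise, β points towards the viewer and α away.

Assumption: which tartrate antipode gives the required epoxide cannot be derived from a transferable model; L-(+)-diisopropyl tartrate is written, and its mirror image takes its place if that proves to be the matched one.

**Route**

Step 1
Reactants: 1 4-hydroxybenzyl alcohol; 2 tert-butyldimethylsilyl chloride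
Product: 3 4-{[tert-butyl(dimethyl)silyl]oxymethyl}phenol
Conditions: TBSCl (1.05 equiv), imidazole, DMF, 0 °C
Reagents that add atoms: tert-butyldimethylsilyl chloride (2), CC(C)(C)[Si](C)(C)Cl
Why: Imidazole-mediated silyl ether formation should take the aliphatic hydroxyl, which outcompetes the un-ionised phenol for the silylimidazolium, so one equivalent of 2 at 0 °C leaves the phenol free for the oxidation.

Step 2
Reactants: 3 4-{[tert-butyl(dimethyl)silyl]oxymethyl}phenol
Product: 4 4-{[tert-butyl(dimethyl)silyl]oxymethyl}-4-hydroxycyclohexa-2,5-dien-1-one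
Conditions: PhI(OAc)2 (1.1 equiv), MeCN/H2O (4:1), 0 °C
Reagents that add atoms: water, O
Why: Oxidative dearomatisation of a para-substituted phenol with trivalent iodine: ligand exchange at iodine activates the phenol, water attacks the substituted para carbon and iodobenzene leaves, giving the para-quinol in which C1 is a prochiral quaternary carbinol, so no stereocentre is formed.

Step 3
Reactants: 4 4-{[tert-butyl(dimethyl)silyl]oxymethyl}-4-hydroxycyclohexa-2,5-dien-1-one
Product: 6 cis-epoxy quinol (1R,5S,6S)-5-{[tert-butyl(dimethyl)silyl]oxymethyl}-5-hydroxy-7-oxabicyclo[4.1.0]hept-3-en-2-one, via peroxy enolate 5 (not isolated)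
Conditions: Ph3COOH (1.1 equiv), NaN(SiMe3)2, L-(+)-diisopropyl tartrate, 4 Å MS, toluene, −60 °C
Reagents that add atoms: trityl hydroperoxide, OOC(c1ccccc1)(c1ccccc1)c1ccccc1
Why: Proposed new method: NaN(SiMe3)2 deprotonates 4, the tartrate and the hydroperoxide, and within the tartrate-bound aggregate held at the C1 alkoxide the trityl peroxide anion should add in conjugate (Weitz–Scheffer) fashion to C2, giving enolate 5, whose C3 carbon then displaces trityl oxide from the proximal peroxide oxygen. The closest known reaction types are the hydroxyl-directed syn epoxidation of para-quinols by alkaline hydroperoxides, which is racemic, and the tartrate-mediated asymmetric nucleophilic epoxidation of hydroxyl-bearing quinone monoketals with this same reagent set. The oxirane, the one ring formed, closes by 3-exo-tet attack of the enolate carbon C3 on oxygen. C2 and C3 are set by delivery from the C1 alkoxide, which puts the oxirane cis to the hydroxyl, and C1 turns into a stereocentre through the choice between the enantiotopic C2=C3 and C5=C6 alkenes, a choice only the chiral tartrate can make. The step needs enantiotopic-group selectivity and a stop after one epoxidation: the free tertiary hydroxyl of 4 ties the substrate to the chiral aggregate, the bulky trityl peroxide is slow in the unbound background reaction, the hydroperoxide is held near one equivalent, and the minor enantiomer, which still carries the favoured alkene, should be drained to the achiral bis-epoxide. At −60 °C in toluene the alkoxide should neither shift the silyl group from O7 to O1 nor attack the silyl ether, conditions that an ester at O7 would not survive.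

Step 4
Reactants: 6 cis-epoxy quinol
Product: 7 keto triol 2β,3β-epoxy-1β,5α,6α-trihydroxy-1-{[tert-butyl(dimethyl)silyl]oxymethyl}cyclohexan-4-one
Conditions: OsO4 (5 mol %), NMO, acetone/H2O, rt
Reagents that add atoms: osmium tetroxide, O=[Os](=O)(=O)=O; N-methylmorpholine N-oxide, C[N+]1([O-])CCOCC1; water, O
Why: OsO4/NMO dihydroxylation of the remaining enone alkene: the concerted [3+2] addition is suprafacial, so O5 and O6 end up cis to each other, and it should take the α face, anti to the allylic C1–O bond as is usual for osmylation of allylic alcohols and away from the pseudoaxial hydroxyl and the β oxirane, which sets C5 and C6.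

Step 5
Reactants: 7 keto triol
Product: 8 keto acetonide 2β,3β-epoxy-1β-hydroxy-5α,6α-(isopropylidenedioxy)-1-{[tert-butyl(dimethyl)silyl]oxymethyl}cyclohexan-4-one
Conditions: Me2C(OMe)2, PPTS (cat.), acetone, rt
Reagents that add atoms: 2,2-dimethoxypropane, COC(C)(C)OC
Why: Acid-catalysed transketalisation (acetonide formation) picks the one cis-1,2-diol, O5/O6, for a cis-fused dioxolane while the trans-disposed tertiary O1 stays free; the acetal shuts down retro-aldol cleavage of the β-hydroxy ketone and later tells O5/O6 apart from O2.

Step 6
Reactants: 8 keto acetonide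
Product: 11 allylic diol 1-{[tert-butyl(dimethyl)silyl]oxymethyl}-5α,6α-(isopropylidenedioxy)cyclohex-3-ene-1β,2β-diol, via hydrazone 9 (not isolated), via alkenyldiazene 10 (not isolated)
Conditions: N2H4·H2O, AcOH, MeOH, 0 °C → rt
Reagents that add atoms: none
Why: Wharton transposition: the C4 hydrazone 9 opens the strained oxirane at C3–O to the alkenyldiazene 10, which loses N2 with delivery of hydrogen to C4, so that the C4 oxygen is removed, C3=C4 is formed and the untouched C2–O bond keeps its β configuration, while the far poorer acetal leaving group at C5 stays in place and the cis ring fusion holds C5.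

Step 7
Reactants: 11 allylic diol; 12 benzoyl chloride
Product: 13 2β-benzoyloxy-1-{[tert-butyl(dimethyl)silyl]oxymethyl}-5α,6α-(isopropylidenedioxy)cyclohex-3-en-1β-ol
Conditions: BzCl (1.2 equiv), pyridine, DMAP (cat.), CH2Cl2, 0 °C
Reagents that add atoms: benzoyl chloride (12), O=C(Cl)c1ccccc1
Why: DMAP-catalysed acylation (nucleophilic catalysis through the N-benzoylpyridinium ion) esterifies the secondary allylic C2 hydroxyl, the only reactive hydroxyl left, since the tertiary C1 hydroxyl does not acylate at 0 °C.

Step 8
Reactants: 13 C2 benzoate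
Product: 14 (1R,2S,5S,6S)-1,5,6-trihydroxy-1-(hydroxymethyl)cyclohex-3-en-2-yl benzoate
Conditions: TFA/H2O (9:1), 0 °C → rt; evaporation from toluene, no basic wash
Reagents that add atoms: none
Why: Aqueous acid hydrolysis removes the isopropylidene acetal and the primary silyl ether in one operation, the benzoate being stable to acid and acyl migration being slow without base, so that O2 stays esterified and no stereocentre is touched.

Step 9
Reactants: 14 tetraol 2-benzoate; 12 benzoyl chloride
Product: 16 target [(1R,2S,5S,6S)-2,5-bis(benzoyloxy)-1,6-dihydroxycyclohex-3-en-1-yl]methyl benzoate, via dibenzoate 15 (not isolated)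
Conditions: BzCl (2.1 equiv), pyridine, CH2Cl2, −30 → 0 °C
Reagents that add atoms: benzoyl chloride (12), O=C(Cl)c1ccccc1
Why: Kinetically controlled acylation should follow the order primary C7 hydroxyl (giving 15) then allylic pseudoequatorial C5 hydroxyl, and stop there with 2.1 equivalents at low temperature because the C6 hydroxyl is axial and wedged against the quaternary C1 in the half-chair that keeps C7 equatorial, and the C1 hydroxyl is tertiary.

**Compound list**

1 | 4-hydroxybenzyl alcohol | OCc1ccc(O)cc1 | starting material
2 | tert-butyldimethylsilyl chloride | CC(C)(C)[Si](C)(C)Cl | starting material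
3 | 4-{[tert-butyl(dimethyl)silyl]oxymethyl}phenol | CC(C)(C)[Si](C)(C)OCc1ccc(O)cc1 | intermediate
4 | 4-{[tert-butyl(dimethyl)silyl]oxymethyl}-4-hydroxycyclohexa-2,5-dien-1-one (achiral para-quinol, precursor of the key step) | CC(C)(C)[Si](C)(C)OCC1(O)C=CC(=O)C=C1 | intermediate
5 | peroxy enolate, not isolated: disodium salt with 1β-oxido, 2β-(triphenylmethylperoxy), C3=C4 enolate (4-oxido) and C5=C6 alkene | CC(C)(C)[Si](C)(C)OC[C@]1([O-])[C@@H](OOC(c2ccccc2)(c2ccccc2)c2ccccc2)C=C([O-])C=C1.[Na+].[Na+] | intermediate
6 | (1R,5S,6S)-5-{[tert-butyl(dimethyl)silyl]oxymethyl}-5-hydroxy-7-oxabicyclo[4.1.0]hept-3-en-2-one (1β-hydroxyl, 2β,3β-oxirane, C4 ketone, C5=C6) | CC(C)(C)[Si](C)(C)OC[C@]1(O)[C@H]2O[C@H]2C(=O)C=C1 | intermediate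
7 | 2β,3β-epoxy-1β,5α,6α-trihydroxy-1-{[tert-butyl(dimethyl)silyl]oxymethyl}cyclohexan-4-one | CC(C)(C)[Si](C)(C)OC[C@]1(O)[C@H]2O[C@H]2C(=O)[C@H](O)[C@@H]1O | intermediate
8 | 2β,3β-epoxy-1β-hydroxy-5α,6α-(isopropylidenedioxy)-1-{[tert-butyl(dimethyl)silyl]oxymethyl}cyclohexan-4-one | CC(C)(C)[Si](C)(C)OC[C@]1(O)[C@H]2O[C@H]2C(=O)[C@@H]3OC(C)(C)O[C@H]13 | intermediate
9 | C4 hydrazone of 8, not isolated (C=N geometry open) | CC(C)(C)[Si](C)(C)OC[C@]1(O)[C@H]2O[C@H]2C(=NN)[C@@H]3OC(C)(C)O[C@H]13 | intermediate
10 | alkenyldiazene, not isolated: 4-diazenyl-1-{[tert-butyl(dimethyl)silyl]oxymethyl}-5α,6α-(isopropylidenedioxy)cyclohex-3-ene-1β,2β-diol | CC(C)(C)[Si](C)(C)OC[C@]1(O)[C@@H](O)C=C(N=N)[C@@H]2OC(C)(C)O[C@H]12 | intermediate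
11 | 1-{[tert-butyl(dimethyl)silyl]oxymethyl}-5α,6α-(isopropylidenedioxy)cyclohex-3-ene-1β,2β-diol | CC(C)(C)[Si](C)(C)OC[C@]1(O)[C@@H](O)C=C[C@@H]2OC(C)(C)O[C@H]12 | intermediate
12 | benzoyl chloride | O=C(Cl)c1ccccc1 | starting material
13 | 2β-benzoyloxy-1-{[tert-butyl(dimethyl)silyl]oxymethyl}-5α,6α-(isopropylidenedioxy)cyclohex-3-en-1β-ol | CC(C)(C)[Si](C)(C)OC[C@]1(O)[C@@H](OC(=O)c2ccccc2)C=C[C@@H]3OC(C)(C)O[C@H]13 | intermediate
14 | (1R,2S,5S,6S)-1,5,6-trihydroxy-1-(hydroxymethyl)cyclohex-3-en-2-yl benzoate | OC[C@]1(O)[C@@H](OC(=O)c2ccccc2)C=C[C@H](O)[C@@H]1O | intermediate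
15 | [(1R,2S,5S,6S)-2-(benzoyloxy)-1,5,6-trihydroxycyclohex-3-en-1-yl]methyl benzoate (not isolated in step 9) | O=C(OC[C@]1(O)[C@@H](OC(=O)c2ccccc2)C=C[C@H](O)[C@@H]1O)c1ccccc1 | intermediate
16 | [(1R,2S,5S,6S)-2,5-bis(benzoyloxy)-1,6-dihydroxycyclohex-3-en-1-yl]methyl benzoate | O=C(OC[C@]1(O)[C@@H](OC(=O)c2ccccc2)C=C[C@H](OC(=O)c2ccccc2)[C@@H]1O)c1ccccc1 | target

**Count and risks**

Total step count: 9. Longest linear sequence: 9 steps (1 → 16).

Steps most likely to fail:

1. Step 3. The tartrate-bound aggregate may discriminate poorly between the two enantiotopic alkenes, or peroxide transfer from the hindered tertiary alkoxide may be sluggish, so that enantiomeric purity or conversion falls short. The fallback uses known chemistry and sets out from 4. The hydroxyl-directed syn epoxidation is run without chiral control (t-BuOOH, DBU, CH2Cl2, 0 °C). This should give the cis-epoxy quinol as the racemate, that is 6 together with its mirror image, the enantiomeric epoxy quinol F1. The two are parted by preparative chromatography on a polysaccharide chiral stationary phase, and enantiopure 6 re-enters the route at step 4.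

2. Step 6. Hydrazone formation at the crowded ketone flanked by two oxygenated carbons may stall, or the alkenyldiazene may be diverted by over-reduction or by hydrazine attack on the oxirane. The fallback sets out from 8. NaBH4 in MeOH at 0 °C reduces the ketone to the C4 carbinol, epoxy alcohol F2 (either C4 epimer serves). 1,1'-Thiocarbonyldiimidazole converts it into the O-(imidazol-1-ylthiocarbonyl) derivative F3. Bu3SnH and AIBN in toluene at 80 °C then generate the C4 radical, which cleaves the neighbouring C3–O bond of the oxirane; hydrogen transfer to the C2 oxyl radical gives 11, where the route is rejoined. This radical deoxygenation with epoxide fragmentation is the established tin hydride counterpart of the Wharton transposition. A high Bu3SnH concentration is used to outrun β-scission of the oxyl radical.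

3. Step 9. Site selectivity may break down: acylation may reach the C6 hydroxyl before C5 is complete, or the benzoyl group may migrate from O5 to O6. The fallback sets out from 14. One equivalent of 12 at −40 °C is used so that the 2,7-dibenzoate 15 can be isolated. Bu2SnO in refluxing toluene with removal of water converts its cis-5,6-diol into the dibutylstannylene acetal F4. Compound 12 at 0 °C then acylates the tin-activated equatorial oxygen, O5, and the route is rejoined at 16. Selectivity then rests on tin activation and not on relative rates.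

Further compounds
F1 | step 3 | (1S,5R,6R)-5-{[tert-butyl(dimethyl)silyl]oxymethyl}-5-hydroxy-7-oxabicyclo[4.1.0]hept-3-en-2-one (mirror image of 6) | CC(C)(C)[Si](C)(C)OC[C@@]1(O)[C@@H]2O[C@@H]2C(=O)C=C1
F2 | step 6 | 2β,3β-epoxy-5α,6α-(isopropylidenedioxy)-1-{[tert-butyl(dimethyl)silyl]oxymethyl}cyclohexane-1β,4-diol (C4 configuration open) | CC(C)(C)[Si](C)(C)OC[C@]1(O)[C@H]2O[C@H]2C(O)[C@@H]3OC(C)(C)O[C@H]13
F3 | step 6 | O4-(imidazol-1-ylthiocarbonyl) derivative of F2 | CC(C)(C)[Si](C)(C)OC[C@]1(O)[C@H]2O[C@H]2C(OC(=S)n2ccnc2)[C@@H]3OC(C)(C)O[C@H]13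
F4 | step 9 | 5α,6α-O-dibutylstannylene acetal of 15 | O=C(OC[C@]1(O)[C@@H](OC(=O)c2ccccc2)C=C[C@@H]2O[Sn](CCCC)(CCCC)O[C@H]12)c1ccccc1
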